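The side chain is counted from the benzylic carbon C1 to the methyl carbon C17. The target is 5-[(8Z,11S)-11-hydroxyheptadec-8-en-1-yl]benzene-1,3-diol, released last by fluoride removal of two phenolic TIPS groups.
Key disconnection C10–C11: heptanal (C11–C17) and an R-configured secondary allylic pinacol boronate (boron on C8, terminal vinyl group C9=C10) combine in a chair-shaped, boron-templated hetero-[3,3] shift. This forms the bond, moves the alkene to C8=C9 as the Z isomer, and passes the chirality of C8 to C11.
Enabling feature: the homoallylic alcohol array O–C11–C10–C9=C8. These five atoms plus a boron atom on C8 complete the six-membered chair, and because C8 ends as an sp2 carbon the auxiliary C8–B stereocenter disappears without trace.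
The boronate comes from the achiral C1–C8 carbamate by sparteine-mediated lithiation at C8 and 1,2-metalate shift of a vinyl group from boron (C8–C9 bond). The carbamate comes from oct-7-en-1-ol and 5-bromoresorcinol by hydroboration and Suzuki–Miyaura coupling (aryl–C1 bond).
No ring is formed at any stage: the only ring, the benzene ring of the resorcinol (ring A), is bought with 5-bromoresorcinol.

Key step: step 5

Assumption: (R)-TRIP is taken to steer a secondary allyl pinacol boronate to the same aldehyde face (Re) as it does the parent allyl pinacol boronate; for heptanal this face leads to the S carbinol.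

Step 1
Reactants: 1 5-bromobenzene-1,3-diol (5-bromoresorcinol)
Product: 2 1-bromo-3,5-bis(triisopropylsilyloxy)benzene
Conditions: TIPSCl (2.4 equiv), imidazole (5 equiv), DMF, rt
Reagents that add atoms: triisopropylsilyl chloride (TIPSCl), CC(C)[Si](Cl)(C(C)C)C(C)C
Why: Imidazole-promoted silylation of both phenols; the bulky TIPS groups are chosen because they neither direct nor permit ring lithiation in step 4 and leave with fluoride at the end.

Step 2
Reactants: 3 oct-7-en-1-ol
Product: 4 oct-7-en-1-yl N,N-diisopropylcarbamate
Conditions: CbCl (1.2 equiv), Et3N (1.5 equiv), CH2Cl2, reflux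
Reagents that add atoms: N,N-diisopropylcarbamoyl chloride (CbCl), CC(C)N(C(C)C)C(Cl)=O
Why: Acylation of the primary alcohol installs the hindered carbamate that later directs the lithiation and serves as the leaving group of the 1,2-metalate shift.

Step 3
Reactants: 4 oct-7-en-1-yl N,N-diisopropylcarbamate; 2 1-bromo-3,5-bis(triisopropylsilyloxy)benzene
Product: 6 8-[3,5-bis(triisopropylsilyloxy)phenyl]octyl N,N-diisopropylcarbamate, via B-alkyl-9-BBN adduct 5 (not isolated)
Conditions: 9-BBN-H, THF, 0 °C to rt; then 2, Pd(dppf)Cl2·CH2Cl2 (3 mol %), K3PO4 (3 M aq), THF/DMF, 50 °C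
Reagents that add atoms: none
Why: Anti-Markovnikov hydroboration of the terminal alkene followed by B-alkyl Suzuki–Miyaura coupling with the unhindered aryl bromide forms the aryl–C1 bond, and carbamate and TIPS ethers tolerate both stages.

Step 4
Reactants: 6 8-[3,5-bis(triisopropylsilyloxy)phenyl]octyl N,N-diisopropylcarbamate; 7 vinylboronic acid pinacol ester
Product: 10 (R)-2-{10-[3,5-bis(triisopropylsilyloxy)phenyl]dec-1-en-3-yl}-4,4,5,5-tetramethyl-1,3,2-dioxaborolane, via lithiated carbamate 8 (not isolated), via vinyl boronate complex 9 (not isolated)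
Conditions: s-BuLi (1.3 equiv), (−)-sparteine (1.3 equiv), Et2O, −78 °C, 5 h; 7 (1.4 equiv), −78 °C, 1 h; MgBr2·OEt2, −78 °C to reflux, 16 h
Reagents that add atoms: none
Why: Lithiation–borylation: carbamate-directed deprotonation with s-BuLi/(−)-sparteine removes the pro-S hydrogen at C8, the S organolithium is borylated with retention, and the MgBr2-promoted Matteson-type 1,2-metalate shift of the vinyl group displaces the carbamate with inversion, so C8 should be set as R in a boronic ester that is stable toward 1,3-boron shift.

Step 5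
Reactants: 10 (R)-2-{10-[3,5-bis(triisopropylsilyloxy)phenyl]dec-1-en-3-yl}-4,4,5,5-tetramethyl-1,3,2-dioxaborolane; 11 heptanal
Product: 13 bis(triisopropylsilyl) ether of 5-[(8Z,11S)-11-hydroxyheptadec-8-en-1-yl]benzene-1,3-diol, via pinacol borate ester 12 (not isolated)
Conditions: 10 (1.15 equiv), 11 (1.0 equiv), (R)-TRIP [(R)-3,3'-bis(2,4,6-triisopropylphenyl)-1,1'-binaphthyl-2,2'-diyl hydrogen phosphate, 10 mol %], 4 Å MS, toluene, −45 °C; aq NaHCO3 work-up
Reagents that add atoms: none
Why: The phosphoric acid hydrogen-bonds to a boronate oxygen and to the formyl hydrogen, heptanal binds to boron through its oxygen, and the complex reorganises through a closed six-membered chair (B, O, C11, C10, C9, C8) in which the C10–C11 bond forms while the C8–B bond breaks and the double bond moves from C9=C10 to C8=C9, that is a boron-templated hetero-[3,3] shift of Zimmerman–Traxler type. The closest known reaction type is the chiral-phosphoric-acid-catalysed allylboration of aldehydes with secondary (alpha-substituted) allyl boronic esters, which is known to deliver Z-homoallylic alcohols, including the pairing of an enantioenriched boronate with the matching enantiomer of the acid. No ring of the product is closed; only the transient chair is cyclic. The single new stereocenter C11 is controlled twice in the same sense: the R configuration at C8 with the C1–C7 chain axial presents C10 to the Re face of the aldehyde whose hexyl group sits equatorial, and (R)-TRIP prefers the same Re face, so S should result. The step needs attack through C10 rather than C8, Z rather than E geometry and one aldehyde face: delivery through C10 is enforced by the closed transition state and by a boronic ester that cannot shift its boron to C10; the axial C8 substituent, hence the Z alkene, is favoured because the equatorial position clashes with the pinacol methyl groups; and the E pathway of this boronate enantiomer would require the Si face that the catalyst disfavours. With heptanal as the limiting partner, the small share of S boronate left from step 4 is mismatched and should stay largely unreacted, which should raise the enantiomeric purity of the product.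

Step 6
Reactants: 13 bis(triisopropylsilyl) ether of 5-[(8Z,11S)-11-hydroxyheptadec-8-en-1-yl]benzene-1,3-diol
Product: 14 5-[(8Z,11S)-11-hydroxyheptadec-8-en-1-yl]benzene-1,3-diol
Conditions: TBAF (2.5 equiv), AcOH (2.5 equiv), THF, 0 °C to rt
Reagents that add atoms: none
Why: Fluoride-driven desilylation cleaves both aryl silyl ethers, the acetic acid buffer keeps the resorcinol protonated, and neither the C11 carbinol nor the Z alkene is touched.

Compound list
1 | 5-bromobenzene-1,3-diol | Oc1cc(O)cc(Br)c1 | starting material
2 | 1-bromo-3,5-bis(triisopropylsilyloxy)benzene | Brc1cc(O[Si](C(C)C)(C(C)C)C(C)C)cc(O[Si](C(C)C)(C(C)C)C(C)C)c1 | intermediate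
3 | oct-7-en-1-ol | C=CCCCCCCO | starting material
4 | oct-7-en-1-yl N,N-diisopropylcarbamate | C=CCCCCCCOC(=O)N(C(C)C)C(C)C | intermediate
5 | 8-(9-borabicyclo[3.3.1]nonan-9-yl)octyl N,N-diisopropylcarbamate | CC(C)N(C(C)C)C(=O)OCCCCCCCCB1C2CCCC1CCC2 | intermediate
6 | 8-[3,5-bis(triisopropylsilyloxy)phenyl]octyl N,N-diisopropylcarbamate | CC(C)N(C(C)C)C(=O)OCCCCCCCCc1cc(O[Si](C(C)C)(C(C)C)C(C)C)cc(O[Si](C(C)C)(C(C)C)C(C)C)c1 | intermediate
7 | vinylboronic acid pinacol ester | C=CB1OC(C)(C)C(C)(C)O1 | starting material
8 | (S)-1-lithio-8-[3,5-bis(triisopropylsilyloxy)phenyl]octyl N,N-diisopropylcarbamate, (−)-sparteine complex | [Li][C@@H](CCCCCCCc1cc(O[Si](C(C)C)(C(C)C)C(C)C)cc(O[Si](C(C)C)(C(C)C)C(C)C)c1)OC(=O)N(C(C)C)C(C)C | intermediate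
9 | lithium (S)-configured vinyl(alpha-carbamoyloxyalkyl) pinacol boronate complex | [Li+].C=C[B-]1(OC(C)(C)C(C)(C)O1)[C@@H](CCCCCCCc1cc(O[Si](C(C)C)(C(C)C)C(C)C)cc(O[Si](C(C)C)(C(C)C)C(C)C)c1)OC(=O)N(C(C)C)C(C)C | intermediate
10 | (R)-2-{10-[3,5-bis(triisopropylsilyloxy)phenyl]dec-1-en-3-yl}-4,4,5,5-tetramethyl-1,3,2-dioxaborolane | C=C[C@@H](CCCCCCCc1cc(O[Si](C(C)C)(C(C)C)C(C)C)cc(O[Si](C(C)C)(C(C)C)C(C)C)c1)B1OC(C)(C)C(C)(C)O1 | intermediate
11 | heptanal | CCCCCCC=O | starting material
12 | O-(pinacolatoboryl) derivative of 13 at the C11 oxygen, (8Z,11S) | CCCCCC[C@H](OB1OC(C)(C)C(C)(C)O1)C/C=C\CCCCCCCc1cc(O[Si](C(C)C)(C(C)C)C(C)C)cc(O[Si](C(C)C)(C(C)C)C(C)C)c1 | intermediate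
13 | bis(triisopropylsilyl) ether of 5-[(8Z,11S)-11-hydroxyheptadec-8-en-1-yl]benzene-1,3-diol | CCCCCC[C@H](O)C/C=C\CCCCCCCc1cc(O[Si](C(C)C)(C(C)C)C(C)C)cc(O[Si](C(C)C)(C(C)C)C(C)C)c1 | intermediate
14 | 5-[(8Z,11S)-11-hydroxyheptadec-8-en-1-yl]benzene-1,3-diol | CCCCCC[C@H](O)C/C=C\CCCCCCCc1cc(O)cc(O)c1 | target

Total step count: 6. Longest linear sequence: 5 (steps 2, 3, 4, 5, 6).

Steps most likely to fail

Step 5. The reaction may leak through the chair with the C8 substituent equatorial, which erodes the Z geometry. Turnover with an enolisable aliphatic aldehyde may also be slow, so that the less selective uncatalysed pathway competes. The fallback separates the two tasks; it sets out from 11 and 2 and returns at 13. Heptanal 11 is allylated with allylboronic acid pinacol ester and (R)-TRIP in toluene at −30 °C, forming the same C10–C11 bond, to give (S)-dec-1-en-4-ol F1. Nona-1,8-diene in excess is monohydroborated with 9-BBN-H and coupled with 2 (Pd(dppf)Cl2, K3PO4, THF) to give 1-(non-8-en-1-yl)-3,5-bis(triisopropylsilyloxy)benzene F2. Z-selective cross-metathesis of F1 with F2 then uses the cyclometalated ruthenium nitrate Grubbs catalyst C32H41N3O4Ru (N-adamantyl, N-mesityl imidazolinylidene, 2-isopropoxybenzylidene) in THF at 35 °C with removal of ethene. It should set the C8=C9 geometry under catalyst control and give 13.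

Step 4. Deprotonation of the electron-rich ring or of the benzylic position, silyl migration, or an incomplete 1,2-shift may consume the advanced carbamate. The fallback changes the order of fragment union so that the organolithium never meets the arene; it sets out from 4 and returns at 13. Carbamate 4 is lithiated (s-BuLi, (−)-sparteine, Et2O, −78 °C), borylated with 7 and rearranged with MgBr2·OEt2 to give (R)-2-(deca-1,9-dien-3-yl)-4,4,5,5-tetramethyl-1,3,2-dioxaborolane F3. Its (R)-TRIP-catalysed allylboration of 11 should give (7S,9Z)-heptadeca-9,16-dien-7-ol F4. Chemoselective hydroboration of the terminal alkene of F4 with 9-BBN-H (one extra equivalent for the hydroxyl group), followed by Suzuki–Miyaura coupling with 2, attaches ring A last and gives 13.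

Step 3. The phenolic silyl groups may be lost under the warm aqueous base, and the alkylborane may undergo protodeboronation. The fallback uses a non-aqueous sp–sp2 coupling; it sets out from 2 and returns at 6. Commercial oct-7-yn-1-ol is carbamoylated (CbCl, Et3N, CH2Cl2, reflux) to oct-7-yn-1-yl N,N-diisopropylcarbamate F5. Sonogashira coupling of F5 with 2 (Pd(PPh3)2Cl2, CuI, Et3N, 70 °C) gives 8-[3,5-bis(triisopropylsilyloxy)phenyl]oct-7-yn-1-yl N,N-diisopropylcarbamate F6. Full hydrogenation of the alkyne (H2, Pd/C, EtOAc) then gives 6.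

Further compounds
F1 | step 5 | (S)-dec-1-en-4-ol | CCCCCC[C@H](O)CC=C
F2 | step 5 | 1-(non-8-en-1-yl)-3,5-bis(triisopropylsilyloxy)benzene | C=CCCCCCCCc1cc(O[Si](C(C)C)(C(C)C)C(C)C)cc(O[Si](C(C)C)(C(C)C)C(C)C)c1
F3 | step 4 | (R)-2-(deca-1,9-dien-3-yl)-4,4,5,5-tetramethyl-1,3,2-dioxaborolane | C=C[C@@H](CCCCCC=C)B1OC(C)(C)C(C)(C)O1
F4 | step 4 | (7S,9Z)-heptadeca-9,16-dien-7-ol | CCCCCC[C@H](O)C/C=C\CCCCCC=C
F5 | step 3 | oct-7-yn-1-yl N,N-diisopropylcarbamate | C#CCCCCCCOC(=O)N(C(C)C)C(C)C
F6 | step 3 | 8-[3,5-bis(triisopropylsilyloxy)phenyl]oct-7-yn-1-yl N,N-diisopropylcarbamate | CC(C)N(C(C)C)C(=O)OCCCCCCC#Cc1cc(O[Si](C(C)C)(C(C)C)C(C)C)cc(O[Si](C(C)C)(C(C)C)C(C)C)c1
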